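**Plan**
- Retrosynthesis: the sixteen methyl ethers and the D6 ester come off last; ring D is cut at D6–D1 and D4–D3 into ynoate 28 (rings A–C, supplies D1–D3) and keto ester 11 (rings E–G, supplies D4–D6).
- Enabling feature: ring D has oxygen on D1, D3 and D5 and a fourth oxygen on D4. D1–D2–D3 is therefore an aryloxypropiolate, D4–D5–D6 a 4-aryloxyacetoacetate, and the D3 and D5 hydroxyls are the two carbonyl carbons.
- The other four ether bonds (F–G, E–F, A–B, B–C) are each cut between a phenol and a bromobenzaldehyde or boronic acid; the formyl group activates the halide and then becomes the next phenol oxygen.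
- Forward: rings A, B, C, E, F, G are bought as benzenes. F–G then E–F are joined (steps 1–4), A–B then B–C (steps 6–10). Ring D is the only ring built (step 13), followed by decarboxylation and demethylation.
- Stereochemistry: the target has no stereocentre; the (E) double bond of 24 is the only stereo-element and is consumed in step 12.

Key step: step 13

Remark: rings are lettered A to G from the 2,4,6-trihydroxyphenyl end, D1 carries the oxygen to ring C and D4 the oxygen to ring E; 6, 12, 13 and 17 are taken as catalogue compounds, and all electron-rich phenols are handled under argon.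
Abbreviations: ArABC = 6-[2,6-dimethoxy-4-(2,4,6-trimethoxyphenoxy)phenoxy]-2,3,4-trimethoxyphenyl (bonded through C6); ArEFG = 2-[3,5-dimethoxy-4-(3,4,5-trimethoxyphenoxy)phenoxy]-3,4,5-trimethoxyphenyl (bonded through E1).

**Step 1**
Reactants: 1 4-hydroxy-3,5-dimethoxybenzaldehyde (syringaldehyde); 2 (3,4,5-trimethoxyphenyl)boronic acid
Product: 3 3,5-dimethoxy-4-(3,4,5-trimethoxyphenoxy)benzaldehyde
Conditions: Cu(OAc)2 (1 equiv), pyridine, 4 Å MS, CH2Cl2, air, rt
Reagents that add atoms: none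
Why: Chan–Lam oxidative coupling arylates 2,6-disubstituted phenols at room temperature, and the para-formyl group of 1 blocks oxidative para-coupling while standing in for the later F1 oxygen.

**Step 2**
Reactants: 3 3,5-dimethoxy-4-(3,4,5-trimethoxyphenoxy)benzaldehyde
Product: 5 3,5-dimethoxy-4-(3,4,5-trimethoxyphenoxy)phenol, via aryl formate 4 (not isolated)
Conditions: mCPBA, CH2Cl2, 0 °C to rt; then K2CO3 (cat.), MeOH, rt
Reagents that add atoms: mCPBA, O=C(OO)c1cccc(Cl)c1
Why: Baeyer–Villiger oxidation of a benzaldehyde with a para oxygen donor goes by aryl migration (as with 3,4,5-trimethoxybenzaldehyde), and the formate is removed by mild methanolysis.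

**Step 3**
Reactants: 5 3,5-dimethoxy-4-(3,4,5-trimethoxyphenoxy)phenol; 6 2-bromo-3,4,5-trimethoxybenzaldehyde
Product: 7 2-[3,5-dimethoxy-4-(3,4,5-trimethoxyphenoxy)phenoxy]-3,4,5-trimethoxybenzaldehyde
Conditions: CuI (10 mol %), picolinic acid (20 mol %), K3PO4, DMSO, 90 °C
Reagents that add atoms: none
Why: Ullmann ether synthesis in which the ortho-formyl group activates the crowded C–Br bond of 6 and the nucleophile 5 is an unhindered phenol.

**Step 4**
Reactants: 7 2-[3,5-dimethoxy-4-(3,4,5-trimethoxyphenoxy)phenoxy]-3,4,5-trimethoxybenzaldehyde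
Product: 9 ArEFG–OH (2-[3,5-dimethoxy-4-(3,4,5-trimethoxyphenoxy)phenoxy]-3,4,5-trimethoxyphenol), via aryl formate 8 (not isolated)
Conditions: mCPBA, CH2Cl2, 0 °C to rt; then K2CO3 (cat.), MeOH, rt
Reagents that add atoms: mCPBA, O=C(OO)c1cccc(Cl)c1
Why: Baeyer–Villiger oxidation with aryl migration, favoured by the ortho-aryloxy and para-methoxy donors, frees the E1 hydroxyl next to the only ring-E hydrogen.

**Step 5**
Reactants: 9 ArEFG–OH; 10 methyl 4-chloro-3-oxobutanoate
Product: 11 methyl 4-(ArEFG-oxy)-3-oxobutanoate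
Conditions: NaH (2.2 equiv), THF, 0 °C to rt
Reagents that add atoms: none
Why: Williamson alkylation of the sodium phenoxide at the γ-chloride, the standard route to 4-aryloxyacetoacetates, with the second equivalent of NaH holding the keto ester as its enolate against self-condensation.

**Step 6**
Reactants: 12 2,4,6-trimethoxyphenol; 13 4-bromo-2,6-dimethoxybenzaldehyde
Product: 14 2,6-dimethoxy-4-(2,4,6-trimethoxyphenoxy)benzaldehyde
Conditions: CuI (10 mol %), picolinic acid (20 mol %), K3PO4, DMSO, 90 °C, Ar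
Reagents that add atoms: none
Why: Ullmann ether synthesis with the picolinic acid ligand tolerates a 2,6-disubstituted phenol, and the bromide of 13 is unhindered and activated by the para-formyl group.

**Step 7**
Reactants: 14 2,6-dimethoxy-4-(2,4,6-trimethoxyphenoxy)benzaldehyde
Product: 16 2,6-dimethoxy-4-(2,4,6-trimethoxyphenoxy)phenol, via aryl formate 15 (not isolated)
Conditions: mCPBA (1.05 equiv), CH2Cl2, 0 °C; then K2CO3 (cat.), degassed MeOH, rt
Reagents that add atoms: mCPBA, O=C(OO)c1cccc(Cl)c1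
Why: Baeyer–Villiger oxidation of an aldehyde flanked by two methoxy groups should be much faster than peracid attack on ring A, as in the routine conversion of 2,4,6-trimethoxybenzaldehyde into its phenol.

**Step 8**
Reactants: 17 5-bromo-1,2,3-trimethoxybenzene
Product: 19 6-bromo-2,3,4-trimethoxybenzaldehyde, via chloro ether 18 (not isolated)
Conditions: Cl2CHOMe, TiCl4, CH2Cl2, –10 to 0 °C; then H2O
Reagents that add atoms: dichloromethyl methyl ether, COC(Cl)Cl; water, O
Why: Rieche formylation can give only one isomer because the two free positions of 17 are equivalent, and each is ortho and para to methoxy groups.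

**Step 9**
Reactants: 16 2,6-dimethoxy-4-(2,4,6-trimethoxyphenoxy)phenol; 19 6-bromo-2,3,4-trimethoxybenzaldehyde
Product: 20 6-[2,6-dimethoxy-4-(2,4,6-trimethoxyphenoxy)phenoxy]-2,3,4-trimethoxybenzaldehyde
Conditions: CuI (10 mol %), picolinic acid (20 mol %), K3PO4, DMSO, 100 °C, Ar
Reagents that add atoms: none
Why: Ullmann ether synthesis with an ortho-formyl-activated bromide, the classical way to tri-ortho-substituted polymethoxy diaryl ethers from 2,6-dimethoxyphenols.

**Step 10**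
Reactants: 20 6-[2,6-dimethoxy-4-(2,4,6-trimethoxyphenoxy)phenoxy]-2,3,4-trimethoxybenzaldehyde
Product: 22 ArABC–OH (6-[2,6-dimethoxy-4-(2,4,6-trimethoxyphenoxy)phenoxy]-2,3,4-trimethoxyphenol), via aryl formate 21 (not isolated)
Conditions: mCPBA (1.05 equiv), CH2Cl2, 0 °C; then K2CO3 (cat.), degassed MeOH, rt
Reagents that add atoms: mCPBA, O=C(OO)c1cccc(Cl)c1
Why: Baeyer–Villiger oxidation with aryl migration, favoured by the two ortho oxygen donors, frees the crowded C6 hydroxyl.

**Step 11**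
Reactants: 22 ArABC–OH; 23 trichloroethylene
Product: 24 (E)-1,2-dichloroethenyl ArABC ether
Conditions: K2CO3, DMF, 70 °C
Reagents that add atoms: none
Why: the phenoxide adds anti to dichloroacetylene formed in the flask from trichloroethylene, a known route to aryl (E)-1,2-dichlorovinyl ethers whose small electrophile tolerates a di-ortho-substituted phenoxide.

**Step 12**
Reactants: 24 (E)-1,2-dichloroethenyl ArABC ether; 25 methyl chloroformate
Product: 28 methyl 3-(ArABC-oxy)prop-2-ynoate, via chloroethynyl ether 26 (not isolated), via lithium acetylide 27 (not isolated)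
Conditions: n-BuLi (2.2 equiv), THF, –78 °C; then ClCO2Me, –78 to –20 °C
Reagents that add atoms: none
Why: n-BuLi effects dehydrochlorination and then chlorine–lithium exchange to the lithium aryloxyacetylide, whose C-acylation by a chloroformate is the known route to 3-alkoxy- and 3-aryloxypropiolates, while ring lithiation of methoxyarenes does not compete at –78 °C.

**Step 13**
Reactants: 11 methyl 4-(ArEFG-oxy)-3-oxobutanoate; 28 methyl 3-(ArABC-oxy)prop-2-ynoate
Product: 30 methyl 6-(ArABC-oxy)-3-(ArEFG-oxy)-2,4-dihydroxybenzoate, via Michael adduct 29 (not isolated)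
Conditions: NaH (1.05 equiv), THF, 0 °C, then 28, 0 °C to rt; then LDA (2.2 equiv), –78 to 0 °C; then 1 M HCl
Reagents that add atoms: none
Why: Proposed new method: the sodium enolate of 11 should add through C2 to the aryloxy-bearing β-carbon of the push–pull ynoate 28 (bond D6–D1), and the vinyl anion is quenched at once by the acidic C2–H, giving the delocalised anion of glutaconate 29 in which the enoate geometry can equilibrate. LDA then removes a C4 proton, acidified by the ketone and its aryloxy group, and this carbon attacks the acrylate ester in a 6-(enolendo)-exo-trig Claisen closure of ring D (bond D4–D3); loss of methoxide and enolisation give the aromatic resorcylate without an oxidant because the acceptor is at the alkyne oxidation level. The closest known reactions are the Michael–Claisen syntheses of orsellinates and olivetol esters from β-keto esters or malonates with unsaturated or acetylenic carbonyl compounds, and conjugate additions to 3-alkoxypropiolates; new here are the aryloxy groups on the acceptor β-carbon and on the donor γ-carbon. No stereocentre is formed. The step needs C2 to react before C4, which one equivalent of NaH secures because no dianion is present in the Michael stage, and C- over O-acylation, which is favoured because the dianion of 29 is most nucleophilic at its terminal carbon and only C-acylation ends in irreversible aromatisation. Loss of the ABC aryloxide from the vinyl anion is the main competing path and is countered by the fast internal proton transfer.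

**Step 14**
Reactants: 30 methyl 6-(ArABC-oxy)-3-(ArEFG-oxy)-2,4-dihydroxybenzoate
Product: 32 5-(ArABC-oxy)-2-(ArEFG-oxy)benzene-1,3-diol, via carboxylic acid 31 (not isolated)
Conditions: NaOH, H2O/MeOH, reflux, Ar; then HCl, 60 °C
Reagents that add atoms: none
Why: saponification of a 2,4-dihydroxybenzoate followed by protodecarboxylation of the phloroglucinol-type acid, as in the standard conversion of resorcylate esters into resorcinols.

**Step 15**
Reactants: 32 5-(ArABC-oxy)-2-(ArEFG-oxy)benzene-1,3-diol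
Product: 33 the target heptamer (CNP0292517.0)
Conditions: BBr3 (excess), CH2Cl2, –78 °C to rt, Ar; then MeOH, H2O
Reagents that add atoms: none
Why: BBr3 cleaves aryl methyl ethers by bromide attack on the methyl group of the boron-bound ether, whereas the six diaryl ether bonds have no sp3 carbon and should stay intact.

**Compound list**
1 | 4-hydroxy-3,5-dimethoxybenzaldehyde (syringaldehyde) | COc1cc(C=O)cc(OC)c1O | starting material
2 | (3,4,5-trimethoxyphenyl)boronic acid | COc1cc(B(O)O)cc(OC)c1OC | starting material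
3 | 3,5-dimethoxy-4-(3,4,5-trimethoxyphenoxy)benzaldehyde | COc1cc(C=O)cc(OC)c1Oc1cc(OC)c(OC)c(OC)c1 | intermediate
4 | 3,5-dimethoxy-4-(3,4,5-trimethoxyphenoxy)phenyl formate | COc1cc(OC=O)cc(OC)c1Oc1cc(OC)c(OC)c(OC)c1 | intermediate (not isolated)
5 | 3,5-dimethoxy-4-(3,4,5-trimethoxyphenoxy)phenol | COc1cc(O)cc(OC)c1Oc1cc(OC)c(OC)c(OC)c1 | intermediate
6 | 2-bromo-3,4,5-trimethoxybenzaldehyde | COc1cc(C=O)c(Br)c(OC)c1OC | starting material
7 | 2-[3,5-dimethoxy-4-(3,4,5-trimethoxyphenoxy)phenoxy]-3,4,5-trimethoxybenzaldehyde | COc1cc(C=O)c(Oc2cc(OC)c(Oc3cc(OC)c(OC)c(OC)c3)c(OC)c2)c(OC)c1OC | intermediate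
8 | ArEFG formate | COc1cc(OC=O)c(Oc2cc(OC)c(Oc3cc(OC)c(OC)c(OC)c3)c(OC)c2)c(OC)c1OC | intermediate (not isolated)
9 | ArEFG–OH, 2-[3,5-dimethoxy-4-(3,4,5-trimethoxyphenoxy)phenoxy]-3,4,5-trimethoxyphenol | COc1cc(O)c(Oc2cc(OC)c(Oc3cc(OC)c(OC)c(OC)c3)c(OC)c2)c(OC)c1OC | intermediate
10 | methyl 4-chloro-3-oxobutanoate | COC(=O)CC(=O)CCl | starting material
11 | methyl 4-(ArEFG-oxy)-3-oxobutanoate | COC(=O)CC(=O)COc1cc(OC)c(OC)c(OC)c1Oc1cc(OC)c(Oc2cc(OC)c(OC)c(OC)c2)c(OC)c1 | intermediate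
12 | 2,4,6-trimethoxyphenol | COc1cc(OC)c(O)c(OC)c1 | starting material
13 | 4-bromo-2,6-dimethoxybenzaldehyde | COc1cc(Br)cc(OC)c1C=O | starting material
14 | 2,6-dimethoxy-4-(2,4,6-trimethoxyphenoxy)benzaldehyde | COc1cc(OC)c(Oc2cc(OC)c(C=O)c(OC)c2)c(OC)c1 | intermediate
15 | 2,6-dimethoxy-4-(2,4,6-trimethoxyphenoxy)phenyl formate | COc1cc(OC)c(Oc2cc(OC)c(OC=O)c(OC)c2)c(OC)c1 | intermediate (not isolated)
16 | 2,6-dimethoxy-4-(2,4,6-trimethoxyphenoxy)phenol | COc1cc(OC)c(Oc2cc(OC)c(O)c(OC)c2)c(OC)c1 | intermediate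
17 | 5-bromo-1,2,3-trimethoxybenzene | COc1cc(Br)cc(OC)c1OC | starting material
18 | 1-bromo-2-[chloro(methoxy)methyl]-3,4,5-trimethoxybenzene (racemic) | COC(Cl)c1c(Br)cc(OC)c(OC)c1OC | intermediate (not isolated)
19 | 6-bromo-2,3,4-trimethoxybenzaldehyde | COc1cc(Br)c(C=O)c(OC)c1OC | intermediate
20 | 6-[2,6-dimethoxy-4-(2,4,6-trimethoxyphenoxy)phenoxy]-2,3,4-trimethoxybenzaldehyde | COc1cc(Oc2c(OC)cc(Oc3c(OC)cc(OC)cc3OC)cc2OC)c(C=O)c(OC)c1OC | intermediate
21 | ArABC formate | COc1cc(Oc2c(OC)cc(Oc3c(OC)cc(OC)cc3OC)cc2OC)c(OC=O)c(OC)c1OC | intermediate (not isolated)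
22 | ArABC–OH, 6-[2,6-dimethoxy-4-(2,4,6-trimethoxyphenoxy)phenoxy]-2,3,4-trimethoxyphenol | COc1cc(Oc2c(OC)cc(Oc3c(OC)cc(OC)cc3OC)cc2OC)c(O)c(OC)c1OC | intermediate
23 | trichloroethylene | ClC=C(Cl)Cl | starting material
24 | (E)-1,2-dichloroethenyl ArABC ether | Cl/C=C(/Cl)Oc1c(OC)c(OC)c(OC)cc1Oc1c(OC)cc(Oc2c(OC)cc(OC)cc2OC)cc1OC | intermediate
25 | methyl chloroformate | COC(=O)Cl | starting material
26 | chloroethynyl ArABC ether | ClC#COc1c(OC)c(OC)c(OC)cc1Oc1c(OC)cc(Oc2c(OC)cc(OC)cc2OC)cc1OC | intermediate (not isolated)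
27 | lithium (ArABC-oxy)acetylide | [Li]C#COc1c(OC)c(OC)c(OC)cc1Oc1c(OC)cc(Oc2c(OC)cc(OC)cc2OC)cc1OC | intermediate (not isolated)
28 | methyl 3-(ArABC-oxy)prop-2-ynoate | COC(=O)C#COc1c(OC)c(OC)c(OC)cc1Oc1c(OC)cc(Oc2c(OC)cc(OC)cc2OC)cc1OC | intermediate
29 | dimethyl 3-(ArABC-oxy)-4-[(ArEFG-oxy)acetyl]pent-2-enedioate (racemic, double-bond isomers interconverting through its anion) | COC(=O)C=C(Oc1c(OC)c(OC)c(OC)cc1Oc1c(OC)cc(Oc2c(OC)cc(OC)cc2OC)cc1OC)C(C(=O)OC)C(=O)COc1cc(OC)c(OC)c(OC)c1Oc1cc(OC)c(Oc2cc(OC)c(OC)c(OC)c2)c(OC)c1 | intermediate (not isolated)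
30 | methyl 6-(ArABC-oxy)-3-(ArEFG-oxy)-2,4-dihydroxybenzoate | COC(=O)c1c(O)c(Oc2cc(OC)c(OC)c(OC)c2Oc2cc(OC)c(Oc3cc(OC)c(OC)c(OC)c3)c(OC)c2)c(O)cc1Oc1c(OC)c(OC)c(OC)cc1Oc1c(OC)cc(Oc2c(OC)cc(OC)cc2OC)cc1OC | intermediate
31 | 6-(ArABC-oxy)-3-(ArEFG-oxy)-2,4-dihydroxybenzoic acid | OC(=O)c1c(O)c(Oc2cc(OC)c(OC)c(OC)c2Oc2cc(OC)c(Oc3cc(OC)c(OC)c(OC)c3)c(OC)c2)c(O)cc1Oc1c(OC)c(OC)c(OC)cc1Oc1c(OC)cc(Oc2c(OC)cc(OC)cc2OC)cc1OC | intermediate (not isolated)
32 | 5-(ArABC-oxy)-2-(ArEFG-oxy)benzene-1,3-diol | Oc1cc(Oc2c(OC)c(OC)c(OC)cc2Oc2c(OC)cc(Oc3c(OC)cc(OC)cc3OC)cc2OC)cc(O)c1Oc1cc(OC)c(OC)c(OC)c1Oc1cc(OC)c(Oc2cc(OC)c(OC)c(OC)c2)c(OC)c1 | intermediate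
33 | CNP0292517.0, the octadecahydroxy heptamer | Oc1cc(O)c(Oc2cc(O)c(Oc3cc(O)c(O)c(O)c3Oc3cc(O)c(Oc4cc(O)c(O)c(O)c4Oc4cc(O)c(Oc5cc(O)c(O)c(O)c5)c(O)c4)c(O)c3)c(O)c2)c(O)c1 | target

**Totals**
Total: 15 steps. Longest linear sequence: 9 steps (6, 7, 9, 10, 11, 12, 13, 14, 15).

**Steps most likely to fail**

Step 13. The Michael stage may be diverted by expulsion of the ABC aryloxide, the dianion may fail to form, or oxygen acylation may give a pyranone in place of ring D. The fallback uses only Ullmann and Baeyer–Villiger chemistry of the kind already in the route. It sets out from 22 and returns at 33. Phenol 22 is coupled with 13 as in step 6 to give the ABCD aldehyde F1. Peracid converts this through its formate F2 into the ABCD phenol F3. Coupling of F3 with 19 as in step 9 gives the ABCDE aldehyde F4, which is oxidised through formate F5 to the ABCDE phenol F6. A further coupling with 13 gives the ABCDEF aldehyde F7, oxidised through formate F8 to the ABCDEF phenol F9. Ullmann coupling of F9 with 17 gives the octadecamethyl ether of the heptamer F10, and BBr3 as in step 15 would then give 33.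

Step 12. Ring lithiation, over-addition to the chloroformate, or hydration and oligomerisation of the ynoate on isolation may erode the material. The fallback avoids organolithium reagents and the ynoate. It sets out from 22 and returns at 29 within step 13. The potassium phenoxide of 22 (K2CO3, DMF) is treated with methyl 3,3-dichloroacrylate, and vinylic addition–elimination should give methyl 3-chloro-3-(ArABC-oxy)prop-2-enoate F11. The sodium enolate of 11 should then displace the remaining chloride (a better leaving group than aryloxide) by a second addition–elimination. This gives the anion of 29, which is closed with LDA as in step 13.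

Step 15. Cleavage of sixteen methyl ethers may stop short, and the free polyphenol may oxidise in air during work-up and chromatography, leaving mixtures that cannot be separated. The fallback sets out from 32 and returns at 33. After the BBr3 treatment and methanol quench the crude product is acetylated in the same flask (Ac2O, pyridine) to the octadecaacetate F12. This is stable to air and to silica and can be purified and checked for completeness. Methanolysis with anhydrous HCl in degassed MeOH then releases 33 without any phenoxide being formed.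

**Further compounds**
F1 | step 13 | 4-(ArABC-oxy)-2,6-dimethoxybenzaldehyde (ABCD aldehyde) | O=Cc1c(OC)cc(Oc2c(OC)c(OC)c(OC)cc2Oc2c(OC)cc(Oc3c(OC)cc(OC)cc3OC)cc2OC)cc1OC
F2 | step 13 | 4-(ArABC-oxy)-2,6-dimethoxyphenyl formate | O=COc1c(OC)cc(Oc2c(OC)c(OC)c(OC)cc2Oc2c(OC)cc(Oc3c(OC)cc(OC)cc3OC)cc2OC)cc1OC
F3 | step 13 | 4-(ArABC-oxy)-2,6-dimethoxyphenol (ABCD phenol) | Oc1c(OC)cc(Oc2c(OC)c(OC)c(OC)cc2Oc2c(OC)cc(Oc3c(OC)cc(OC)cc3OC)cc2OC)cc1OC
F4 | step 13 | 6-[4-(ArABC-oxy)-2,6-dimethoxyphenoxy]-2,3,4-trimethoxybenzaldehyde (ABCDE aldehyde) | COc1cc(Oc2c(OC)cc(Oc3c(OC)c(OC)c(OC)cc3Oc3c(OC)cc(Oc4c(OC)cc(OC)cc4OC)cc3OC)cc2OC)c(C=O)c(OC)c1OC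
F5 | step 13 | 6-[4-(ArABC-oxy)-2,6-dimethoxyphenoxy]-2,3,4-trimethoxyphenyl formate | COc1cc(Oc2c(OC)cc(Oc3c(OC)c(OC)c(OC)cc3Oc3c(OC)cc(Oc4c(OC)cc(OC)cc4OC)cc3OC)cc2OC)c(OC=O)c(OC)c1OC
F6 | step 13 | 6-[4-(ArABC-oxy)-2,6-dimethoxyphenoxy]-2,3,4-trimethoxyphenol (ABCDE phenol) | COc1cc(Oc2c(OC)cc(Oc3c(OC)c(OC)c(OC)cc3Oc3c(OC)cc(Oc4c(OC)cc(OC)cc4OC)cc3OC)cc2OC)c(O)c(OC)c1OC
F7 | step 13 | ABCDEF aldehyde, 2,6-dimethoxybenzaldehyde carrying the ABCDE aryloxy group at C4 | O=Cc1c(OC)cc(Oc2c(OC)c(OC)c(OC)cc2Oc2c(OC)cc(Oc3c(OC)c(OC)c(OC)cc3Oc3c(OC)cc(Oc4c(OC)cc(OC)cc4OC)cc3OC)cc2OC)cc1OC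
F8 | step 13 | ABCDEF formate | O=COc1c(OC)cc(Oc2c(OC)c(OC)c(OC)cc2Oc2c(OC)cc(Oc3c(OC)c(OC)c(OC)cc3Oc3c(OC)cc(Oc4c(OC)cc(OC)cc4OC)cc3OC)cc2OC)cc1OC
F9 | step 13 | ABCDEF phenol | Oc1c(OC)cc(Oc2c(OC)c(OC)c(OC)cc2Oc2c(OC)cc(Oc3c(OC)c(OC)c(OC)cc3Oc3c(OC)cc(Oc4c(OC)cc(OC)cc4OC)cc3OC)cc2OC)cc1OC
F10 | step 13 | octadecamethyl ether of the heptamer | COc1cc(Oc2c(OC)cc(Oc3c(OC)c(OC)c(OC)cc3Oc3c(OC)cc(Oc4c(OC)c(OC)c(OC)cc4Oc4c(OC)cc(Oc5c(OC)cc(OC)cc5OC)cc4OC)cc3OC)cc2OC)cc(OC)c1OC
F11 | step 12 | methyl 3-chloro-3-(ArABC-oxy)prop-2-enoate (mixture of double-bond isomers) | COC(=O)C=C(Cl)Oc1c(OC)c(OC)c(OC)cc1Oc1c(OC)cc(Oc2c(OC)cc(OC)cc2OC)cc1OC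
F12 | step 15 | octadecaacetate of the heptamer | CC(=O)Oc1cc(OC(C)=O)c(Oc2cc(OC(C)=O)c(Oc3cc(OC(C)=O)c(OC(C)=O)c(OC(C)=O)c3Oc3cc(OC(C)=O)c(Oc4cc(OC(C)=O)c(OC(C)=O)c(OC(C)=O)c4Oc4cc(OC(C)=O)c(Oc5cc(OC(C)=O)c(OC(C)=O)c(OC(C)=O)c5)c(OC(C)=O)c4)c(OC(C)=O)c3)c(OC(C)=O)c2)c(OC(C)=O)c1
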